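The ratio of second to first end groups charged in the noon run was 11.0 %, and the readings of that run put the loss of first end groups at 11.2 % on average, so I took one second end group per first end group lost, whichever way it went.

| flask | first end groups | second end groups | remark | time |
|---|---|---|---|---|
| noon | 0.48 M | 0.053 M | run made earlier |  |
| winter | 0.48 M | 0.86 M | run made earlier |  |
| Friday's | 0.48 M | 0.200 M |  | 2.5 d |
| Tuesday's | 0.25 M | 1.20 M |  | 2.5 d |
| Saturday's | 1.5 M | 1.20 M |  | 2.5 d |
| Wednesday's | 0.25 M | 0.300 M |  | 2.5 d |
| Monday's | 1.5 M | 0.100 M |  | 2.5 d |
| Sunday's | 0.48 M | 0.432 M |  | 2.5 d |

| run | time / h | links / % | first end groups / % |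
|---|---|---|---|
| noon | 3.00 | 2 | 88 |
| noon | 8.00 | 3 | 88 |
| noon | 20.0 | 3 | 90 |
| noon | 40.0 | 2 | 89 |
| winter | 3.00 | 76 | 0 |
| winter | 8.00 | 75 | 6 |
| winter | 20.0 | 77 | 1 |
| winter | 40.0 | 78 | 0 |

(scatter of a reading: 2 percentage points)

- what was read earlier has a scatter of 2 percentage points, one standard deviation

- ranking by amount of links, in percent of the first end groups charged, from high to low, at 2.5 d (Friday's / Tuesday's / Saturday's / Wednesday's / Monday's / Sunday's)
- the amount of links, in percent of the first end groups charged of the flask you put first, at 2.5 d
- the amount of links, in percent of the first end groups charged of the flask you put last, at 2.5 d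

Both runs read flat from 3.00 h on, far short of 2.5 d, so I reckoned end states. In the winter run, the links read 76.5 % on average; I assumed the remainder took a rival route, and that the links' share rises with [second end groups] as [second end groups]/([second end groups] + a constant). At the mean winter level of 0.620 M, that constant came out at 0.190 M. Put back into the integrated share, where the rival amount is the constant times the logarithm of (start level + constant)/(end level + constant), it gave 0.185 M: my crossover level, the [second end groups] at which the selectivity factor between links and the rival route is one. It is a reading, and its weak point is noon: it gives 1.33 % links where the mean reading was 2.50 %.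

For Tuesday's, on that assumed rule, the starting level bounded links from above at 86.7 %. The level after taking up the first end groups, 0.950 M, bounded them from below at 83.7 %. The integral tightened this to 85.3 %. The same reckoning gave Saturday's 55.2 %, Wednesday's 46.4 %, Sunday's 43.6 %, Friday's 13.4 % and Monday's 1.34 %.

The forecast differed: Tuesday's > Wednesday's > Sunday's > Saturday's > Friday's > Monday's, with 98 % on top, above my upper bound, and 0.7 % at the bottom. Its ground: “Everything finishes within hours”, so it went by the ratio of second to first end groups charged.

The flask gave Tuesday's > Saturday's > Wednesday's > Sunday's > Friday's > Monday's, with 86.3 % for Tuesday's, inside my bracket, and 1.43 % for Monday's.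

    first end groups + second end groups → links (k = 2.31 /M/h)
    first end groups + second end groups → rings, rate k2*[first end groups] as long as [second end groups] is above zero (k = 0.391 /h)
    second end groups → decomposed reagent (k = 0.0146 /h)

Tuesday's fell short of complete conversion to links because of the rings: without that step its links stand at 100 %, against 86.3 %. The crossover level had put the rival share there at 14.7 %, and the flask held 13.7 % rings. With 1.0 M of first end groups in Tuesday's recipe, the same level gave me 76.3 % links; the computed flask holds 77.5 %.

The data come from a simulation for an exercise.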